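**Retrosynthetic overview**
1. Testudinariol A (36) ⇒ C2-symmetric bis(allylic chloride) tetraol 35; both oxane rings are closed last, together, by a double intramolecular Williamson etherification (O–CH2 bond).
2. 35 ⇒ (Z,Z)-diester 31 ⇒ two-directional Z-selective Horner–Wadsworth–Emmons olefination of butanedial 29 with two molecules of diaryl phosphonate 27.
3. 27 ⇒ iodide 24 + phosphonoacetate 25; the cyclopentanol of 24 ⇒ Me2AlCl-promoted intramolecular carbonyl-ene reaction of aldehyde 20 (cyclopentane rings formed first, one per half).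
4. 20 ⇒ anti-selective Fráter–Seebach allylation of β-hydroxy ester 8, then hydroboration/oxidation/Wittig to the 4-methylpent-3-enyl chain.
5. 8 ⇒ ketoreductase reduction of achiral β-keto ester 7 (Blaise reaction of nitrile 3, made from 1 + 2).

Assumption: an (R)-selective ketoreductase that accepts keto ester 7 is taken from a commercial screening panel (5-alkoxy-3-oxopentanoates are standard substrates). PMB = 4-methoxybenzyl, TBS = tert-butyldimethylsilyl.

---

**Step 1**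
Reactants: 1 4-methoxybenzyl alcohol; 2 acrylonitrile
Product: 3 3-[(4-methoxybenzyl)oxy]propanenitrile
Conditions: NaH (5 mol %), THF, 0 °C → rt
Reagents that add atoms: none
Why: Base-catalysed oxa-Michael addition (cyanoethylation) of a primary alkoxide to acrylonitrile is fast and clean.

**Step 2**
Reactants: 3 3-[(4-methoxybenzyl)oxy]propanenitrile; 4 methyl bromoacetate
Product: 7 methyl 5-[(4-methoxybenzyl)oxy]-3-oxopentanoate, via Reformatsky reagent 5 (not isolated), via Blaise zinc enaminoate 6 (not isolated)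
Conditions: Zn dust (TMSCl-activated), THF, reflux, slow addition of 4; then 1 M aq. HCl, rt
Reagents that add atoms: water, O
Why: Blaise reaction: the non-basic zinc enolate adds to the nitrile without β-elimination of the alkoxy group, and mild acid hydrolysis of the enaminoate gives the β-keto ester.

**Step 3**
Reactants: 7 methyl 5-[(4-methoxybenzyl)oxy]-3-oxopentanoate
Product: 8 methyl (3R)-3-hydroxy-5-[(4-methoxybenzyl)oxy]pentanoate
Conditions: ketoreductase (R-selective, NADPH-dependent), NADP+ (cat.), i-PrOH (10 vol %), pH 7.0 phosphate buffer, MgSO4 (2 mM), 30 °C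
Reagents that add atoms: none
Why: Biocatalytic asymmetric ketone reduction: the ketoreductase delivers hydride from NADPH (recycled by isopropanol) to one carbonyl face and sets C3 (R), the first stereocentre, in high ee.

**Step 4**
Reactants: 8 methyl (3R)-3-hydroxy-5-[(4-methoxybenzyl)oxy]pentanoate; 9 allyl bromide
Product: 11 methyl (2R,3R)-3-hydroxy-5-[(4-methoxybenzyl)oxy]-2-(prop-2-en-1-yl)pentanoate, via dilithium alkoxide enolate 10 (not isolated)
Conditions: LiN(i-Pr)2 (2.2 equiv), THF, −78 → −20 °C; then 9, DMPU, −78 → −20 °C; H2O quench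
Reagents that add atoms: none
Why: Fráter–Seebach alkylation: the lithium-chelated alkoxide enolate is allylated on the face opposite the C3 substituent, giving the 2,3-anti (2R,3R) product.

**Step 5**
Reactants: 11 methyl (2R,3R)-3-hydroxy-5-[(4-methoxybenzyl)oxy]-2-(prop-2-en-1-yl)pentanoate
Product: 12 methyl (2R,3R)-3-[(tert-butyldimethylsilyl)oxy]-5-[(4-methoxybenzyl)oxy]-2-(prop-2-en-1-yl)pentanoate
Conditions: TBSOTf, 2,6-lutidine, CH2Cl2, −78 → 0 °C
Reagents that add atoms: tert-butyldimethylsilyl trifluoromethanesulfonate, CC(C)(C)[Si](C)(C)OS(=O)(=O)C(F)(F)F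
Why: Silylation of the secondary alcohol under non-nucleophilic base avoids retro-aldol or epimerisation and gives a non-chelating β-silyloxy group for the later ene step.

**Step 6**
Reactants: 12 methyl (2R,3R)-3-[(tert-butyldimethylsilyl)oxy]-5-[(4-methoxybenzyl)oxy]-2-(prop-2-en-1-yl)pentanoate
Product: 14 methyl (2R,3R)-3-[(tert-butyldimethylsilyl)oxy]-2-(3-hydroxypropyl)-5-[(4-methoxybenzyl)oxy]pentanoate, via B-alkyl-9-BBN adduct 13 (not isolated)
Conditions: 9-BBN, THF, 0 °C → rt; then 30% H2O2, aq. NaOAc, 0 °C → rt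
Reagents that add atoms: hydrogen peroxide, OO
Why: Anti-Markovnikov hydroboration–oxidation of the terminal alkene; 9-BBN does not touch the ester and the buffered oxidation spares it.

**Step 7**
Reactants: 14 methyl (2R,3R)-3-[(tert-butyldimethylsilyl)oxy]-2-(3-hydroxypropyl)-5-[(4-methoxybenzyl)oxy]pentanoate
Product: 15 methyl (2R,3R)-3-[(tert-butyldimethylsilyl)oxy]-5-[(4-methoxybenzyl)oxy]-2-(3-oxopropyl)pentanoate
Conditions: Dess–Martin periodinane, NaHCO3, CH2Cl2, 0 °C → rt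
Reagents that add atoms: none
Why: Dess–Martin oxidation of a primary alcohol to the aldehyde under buffered, non-epimerising conditions.

**Step 8**
Reactants: 15 methyl (2R,3R)-3-[(tert-butyldimethylsilyl)oxy]-5-[(4-methoxybenzyl)oxy]-2-(3-oxopropyl)pentanoate; 16 isopropyltriphenylphosphonium iodide
Product: 18 methyl (2R,3R)-3-[(tert-butyldimethylsilyl)oxy]-5-[(4-methoxybenzyl)oxy]-2-(4-methylpent-3-en-1-yl)pentanoate, via isopropylidene phosphorane 17 (not isolated)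
Conditions: 16, n-BuLi (slight deficit), THF, 0 °C; then 15, −78 °C → rt
Reagents that add atoms: none
Why: Wittig olefination of the aldehyde with the non-stabilised isopropylidene ylide installs the trisubstituted alkene (no geometry issue) far faster than any attack on the hindered ester.

**Step 9**
Reactants: 18 methyl (2R,3R)-3-[(tert-butyldimethylsilyl)oxy]-5-[(4-methoxybenzyl)oxy]-2-(4-methylpent-3-en-1-yl)pentanoate
Product: 19 (2S,3R)-3-[(tert-butyldimethylsilyl)oxy]-5-[(4-methoxybenzyl)oxy]-2-(4-methylpent-3-en-1-yl)pentan-1-ol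
Conditions: i-Bu2AlH (2.5 equiv), CH2Cl2, −78 → 0 °C; aq. KNaC4H4O6 work-up
Reagents that add atoms: none
Why: Full hydride reduction of the ester to the primary alcohol (the descriptor at C2 changes by priority only), more dependable than a partial reduction to the aldehyde.

**Step 10**
Reactants: 19 (2S,3R)-3-[(tert-butyldimethylsilyl)oxy]-5-[(4-methoxybenzyl)oxy]-2-(4-methylpent-3-en-1-yl)pentan-1-ol
Product: 20 (2R,3R)-3-[(tert-butyldimethylsilyl)oxy]-5-[(4-methoxybenzyl)oxy]-2-(4-methylpent-3-en-1-yl)pentanal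
Conditions: Dess–Martin periodinane, NaHCO3, CH2Cl2, 0 °C; used at once
Reagents that add atoms: none
Why: Buffered Dess–Martin oxidation gives the α-branched β-silyloxy aldehyde without epimerisation or β-elimination.

**Step 11**
Reactants: 20 (2R,3R)-3-[(tert-butyldimethylsilyl)oxy]-5-[(4-methoxybenzyl)oxy]-2-(4-methylpent-3-en-1-yl)pentanal
Product: 21 (1S,2R,5S)-5-{(1R)-1-[(tert-butyldimethylsilyl)oxy]-3-[(4-methoxybenzyl)oxy]propyl}-2-(prop-1-en-2-yl)cyclopentan-1-ol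
Conditions: Me2AlCl (2.2 equiv), CH2Cl2, −78 → −40 °C; cold 1 M HCl quench
Reagents that add atoms: none
Why: Lewis-acid-promoted intramolecular carbonyl-ene reaction: the closed transition state transfers an allylic H to the Al-bound oxygen on the face of the new C–C bond (OH cis to isopropenyl) with the α side chain pseudo-equatorial (OH trans to it), setting C1 (S) and C2 (R) from C5.

**Step 12**
Reactants: 21 (1S,2R,5S)-5-{(1R)-1-[(tert-butyldimethylsilyl)oxy]-3-[(4-methoxybenzyl)oxy]propyl}-2-(prop-1-en-2-yl)cyclopentan-1-ol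
Product: 22 tert-butyl{[(1S,2R,5R)-5-{(1R)-1-[(tert-butyldimethylsilyl)oxy]-3-[(4-methoxybenzyl)oxy]propyl}-2-(prop-1-en-2-yl)cyclopentyl]oxy}dimethylsilane
Conditions: TBSOTf, 2,6-lutidine, CH2Cl2, 0 °C → rt
Reagents that add atoms: tert-butyldimethylsilyl trifluoromethanesulfonate, CC(C)(C)[Si](C)(C)OS(=O)(=O)C(F)(F)F
Why: The silyl triflate silylates even this flanked secondary alcohol, blocking it against cyclisation onto the later iodide (descriptor at C5 changes by priority only).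

**Step 13**
Reactants: 22 tert-butyl{[(1S,2R,5R)-5-{(1R)-1-[(tert-butyldimethylsilyl)oxy]-3-[(4-methoxybenzyl)oxy]propyl}-2-(prop-1-en-2-yl)cyclopentyl]oxy}dimethylsilane
Product: 23 (3R)-3-[(tert-butyldimethylsilyl)oxy]-3-[(1R,2S,3R)-2-[(tert-butyldimethylsilyl)oxy]-3-(prop-1-en-2-yl)cyclopentyl]propan-1-ol
Conditions: DDQ, CH2Cl2/pH 7 buffer (10:1), 0 °C → rt
Reagents that add atoms: none
Why: Oxidative PMB ether cleavage by DDQ is orthogonal to the silyl ethers and the isopropenyl group.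

**Step 14**
Reactants: 23 (3R)-3-[(tert-butyldimethylsilyl)oxy]-3-[(1R,2S,3R)-2-[(tert-butyldimethylsilyl)oxy]-3-(prop-1-en-2-yl)cyclopentyl]propan-1-ol
Product: 24 tert-butyl{(1R)-1-[(1R,2S,3R)-2-[(tert-butyldimethylsilyl)oxy]-3-(prop-1-en-2-yl)cyclopentyl]-3-iodopropoxy}dimethylsilane
Conditions: I2, PPh3, imidazole, CH2Cl2, 0 °C → rt
Reagents that add atoms: iodine, II
Why: Appel-type iodination converts the unhindered primary alcohol into the primary iodide under neutral conditions.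

**Step 15**
Reactants: 24 tert-butyl{(1R)-1-[(1R,2S,3R)-2-[(tert-butyldimethylsilyl)oxy]-3-(prop-1-en-2-yl)cyclopentyl]-3-iodopropoxy}dimethylsilane; 25 ethyl 2-[bis(2-methylphenoxy)phosphoryl]acetate
Product: 27 ethyl 2-[bis(2-methylphenoxy)phosphoryl]-5-[(tert-butyldimethylsilyl)oxy]-5-[(1R,2S,3R)-2-[(tert-butyldimethylsilyl)oxy]-3-(prop-1-en-2-yl)cyclopentyl]pentanoate (5R; C2 epimers), via sodium phosphonoacetate 26 (not isolated)
Conditions: 25 (2.5 equiv), NaH (2.4 equiv), DMF, 0 °C → rt; then 24, 50 °C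
Reagents that add atoms: none
Why: SN2 C-alkylation of the soft phosphonoacetate carbanion by a primary iodide; excess nucleophile suppresses dialkylation and the new P-bearing centre becomes sp2 in step 17.

**Step 16**
Reactants: 28 1,1,4,4-tetramethoxybutane
Product: 29 butanedial (succinaldehyde)
Conditions: Amberlyst-15 (H+ form), H2O, 60 °C; CH2Cl2 extraction, distillation, used fresh
Reagents that add atoms: water, O
Why: Acid-catalysed acetal hydrolysis gives the monomeric dialdehyde from an achiral precursor.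

**Step 17**
Reactants: 27 ethyl 2-[bis(2-methylphenoxy)phosphoryl]-5-[(tert-butyldimethylsilyl)oxy]-5-[(1R,2S,3R)-2-[(tert-butyldimethylsilyl)oxy]-3-(prop-1-en-2-yl)cyclopentyl]pentanoate (2 equiv); 29 butanedial
Product: 31 diethyl (2Z,6Z)-2,7-bis{(3R)-3-[(tert-butyldimethylsilyl)oxy]-3-[(1R,2S,3R)-2-[(tert-butyldimethylsilyl)oxy]-3-(prop-1-en-2-yl)cyclopentyl]propyl}octa-2,6-dienedioate, via sodium phosphonate carbanion 30 (not isolated)
Conditions: 27 (2.2 equiv), NaH (2.1 equiv), THF, 0 °C; then 29 (1.0 equiv), −78 → 0 °C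
Reagents that add atoms: none
Why: Two-directional Ando-type Z-selective Horner–Wadsworth–Emmons olefination: the electron-poor diaryl phosphonate eliminates under kinetic control, placing the ester cis to the new chain at both trisubstituted alkenes.

**Step 18**
Reactants: 31 diethyl (2Z,6Z)-2,7-bis{(3R)-3-[(tert-butyldimethylsilyl)oxy]-3-[(1R,2S,3R)-2-[(tert-butyldimethylsilyl)oxy]-3-(prop-1-en-2-yl)cyclopentyl]propyl}octa-2,6-dienedioate
Product: 32 (2Z,6Z)-2,7-bis{(3R)-3-[(tert-butyldimethylsilyl)oxy]-3-[(1R,2S,3R)-2-[(tert-butyldimethylsilyl)oxy]-3-(prop-1-en-2-yl)cyclopentyl]propyl}octa-2,6-diene-1,8-diol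
Conditions: i-Bu2AlH (6 equiv), CH2Cl2, −78 °C; aq. KNaC4H4O6 work-up
Reagents that add atoms: none
Why: 1,2-Reduction of both enoates to the allylic alcohols leaves alkene geometry and silyl ethers intact.

**Step 19**
Reactants: 32 (2Z,6Z)-2,7-bis{(3R)-3-[(tert-butyldimethylsilyl)oxy]-3-[(1R,2S,3R)-2-[(tert-butyldimethylsilyl)oxy]-3-(prop-1-en-2-yl)cyclopentyl]propyl}octa-2,6-diene-1,8-diol
Product: 34 (2Z,6Z)-1,8-dichloro-2,7-bis{(3R)-3-[(tert-butyldimethylsilyl)oxy]-3-[(1R,2S,3R)-2-[(tert-butyldimethylsilyl)oxy]-3-(prop-1-en-2-yl)cyclopentyl]propyl}octa-2,6-diene, via bis(methanesulfonate) 33 (not isolated)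
Conditions: MsCl, 2,4,6-collidine, LiCl, DMF, 0 °C
Reagents that add atoms: lithium chloride, [Li+].[Cl-]
Why: Mesylation of the primary allylic alcohols and in-situ SN2 displacement by chloride gives the allylic chlorides without allylic transposition or E/Z change.

**Step 20**
Reactants: 34 (2Z,6Z)-1,8-dichloro-2,7-bis{(3R)-3-[(tert-butyldimethylsilyl)oxy]-3-[(1R,2S,3R)-2-[(tert-butyldimethylsilyl)oxy]-3-(prop-1-en-2-yl)cyclopentyl]propyl}octa-2,6-diene
Product: 35 (2Z,6Z)-1,8-dichloro-2,7-bis{(3R)-3-hydroxy-3-[(1R,2S,3R)-2-hydroxy-3-(prop-1-en-2-yl)cyclopentyl]propyl}octa-2,6-diene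
Conditions: HF·pyridine, pyridine, THF, 0 °C → rt
Reagents that add atoms: none
Why: Buffered acidic fluoride removes all four TBS groups without generating alkoxides or fluoride nucleophiles that could attack the allylic chlorides prematurely.

**Step 21**
Reactants: 35 (2Z,6Z)-1,8-dichloro-2,7-bis{(3R)-3-hydroxy-3-[(1R,2S,3R)-2-hydroxy-3-(prop-1-en-2-yl)cyclopentyl]propyl}octa-2,6-diene
Product: 36 testudinariol A
Conditions: NaH (excess), THF (0.01 M), 0 °C → rt
Reagents that add atoms: none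
Why: Double intramolecular Williamson etherification: each side-chain alkoxide closes a six-membered ring by 6-exo-tet SN2 at the primary allylic chloride (the cyclopentanol oxygen could only form an eight-membered ring), with no stereocentre or alkene geometry touched.

---

**Compound list**
1 | 4-methoxybenzyl alcohol | COc1ccc(CO)cc1 | starting material
2 | acrylonitrile | C=CC#N | starting material
3 | 3-[(4-methoxybenzyl)oxy]propanenitrile | COc1ccc(COCCC#N)cc1 | intermediate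
4 | methyl bromoacetate | COC(=O)CBr | starting material
5 | bromo(2-methoxy-2-oxoethyl)zinc, Reformatsky reagent (not isolated) | COC(=O)C[Zn]Br | intermediate
6 | methyl (2Z)-3-[(bromozincio)amino]-5-[(4-methoxybenzyl)oxy]pent-2-enoate, Blaise adduct (not isolated) | COC(=O)/C=C(/CCOCc1ccc(OC)cc1)N[Zn]Br | intermediate
7 | methyl 5-[(4-methoxybenzyl)oxy]-3-oxopentanoate | COC(=O)CC(=O)CCOCc1ccc(OC)cc1 | intermediate
8 | methyl (3R)-3-hydroxy-5-[(4-methoxybenzyl)oxy]pentanoate | COC(=O)C[C@H](O)CCOCc1ccc(OC)cc1 | intermediate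
9 | allyl bromide | C=CCBr | starting material
10 | dilithium alkoxide enolate of 8 (not isolated) | COC(O[Li])=C[C@H](O[Li])CCOCc1ccc(OC)cc1 | intermediate
11 | methyl (2R,3R)-3-hydroxy-5-[(4-methoxybenzyl)oxy]-2-(prop-2-en-1-yl)pentanoate | COC(=O)[C@H](CC=C)[C@H](O)CCOCc1ccc(OC)cc1 | intermediate
12 | methyl (2R,3R)-3-[(tert-butyldimethylsilyl)oxy]-5-[(4-methoxybenzyl)oxy]-2-(prop-2-en-1-yl)pentanoate | COC(=O)[C@H](CC=C)[C@H](O[Si](C)(C)C(C)(C)C)CCOCc1ccc(OC)cc1 | intermediate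
13 | B-alkyl-9-borabicyclo[3.3.1]nonane adduct of 12 (boron on the terminal carbon; not isolated) | COC(=O)[C@H](CCCB1C2CCCC1CCC2)[C@H](O[Si](C)(C)C(C)(C)C)CCOCc1ccc(OC)cc1 | intermediate
14 | methyl (2R,3R)-3-[(tert-butyldimethylsilyl)oxy]-2-(3-hydroxypropyl)-5-[(4-methoxybenzyl)oxy]pentanoate | COC(=O)[C@H](CCCO)[C@H](O[Si](C)(C)C(C)(C)C)CCOCc1ccc(OC)cc1 | intermediate
15 | methyl (2R,3R)-3-[(tert-butyldimethylsilyl)oxy]-5-[(4-methoxybenzyl)oxy]-2-(3-oxopropyl)pentanoate | COC(=O)[C@H](CCC=O)[C@H](O[Si](C)(C)C(C)(C)C)CCOCc1ccc(OC)cc1 | intermediate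
16 | isopropyltriphenylphosphonium iodide | CC(C)[P+](c1ccccc1)(c1ccccc1)c1ccccc1.[I-] | starting material
17 | (propan-2-ylidene)triphenylphosphorane (not isolated) | CC(C)=P(c1ccccc1)(c1ccccc1)c1ccccc1 | intermediate
18 | methyl (2R,3R)-3-[(tert-butyldimethylsilyl)oxy]-5-[(4-methoxybenzyl)oxy]-2-(4-methylpent-3-en-1-yl)pentanoate | COC(=O)[C@H](CCC=C(C)C)[C@H](O[Si](C)(C)C(C)(C)C)CCOCc1ccc(OC)cc1 | intermediate
19 | (2S,3R)-3-[(tert-butyldimethylsilyl)oxy]-5-[(4-methoxybenzyl)oxy]-2-(4-methylpent-3-en-1-yl)pentan-1-ol | OC[C@H](CCC=C(C)C)[C@H](O[Si](C)(C)C(C)(C)C)CCOCc1ccc(OC)cc1 | intermediate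
20 | (2R,3R)-3-[(tert-butyldimethylsilyl)oxy]-5-[(4-methoxybenzyl)oxy]-2-(4-methylpent-3-en-1-yl)pentanal | O=C[C@H](CCC=C(C)C)[C@H](O[Si](C)(C)C(C)(C)C)CCOCc1ccc(OC)cc1 | intermediate
21 | (1S,2R,5S)-5-{(1R)-1-[(tert-butyldimethylsilyl)oxy]-3-[(4-methoxybenzyl)oxy]propyl}-2-(prop-1-en-2-yl)cyclopentan-1-ol (OH cis to isopropenyl, trans to side chain) | C=C(C)[C@H]1CC[C@H]([C@H](O[Si](C)(C)C(C)(C)C)CCOCc2ccc(OC)cc2)[C@H]1O | intermediate
22 | tert-butyl{[(1S,2R,5R)-5-{(1R)-1-[(tert-butyldimethylsilyl)oxy]-3-[(4-methoxybenzyl)oxy]propyl}-2-(prop-1-en-2-yl)cyclopentyl]oxy}dimethylsilane | C=C(C)[C@H]1CC[C@H]([C@H](O[Si](C)(C)C(C)(C)C)CCOCc2ccc(OC)cc2)[C@H]1O[Si](C)(C)C(C)(C)C | intermediate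
23 | (3R)-3-[(tert-butyldimethylsilyl)oxy]-3-[(1R,2S,3R)-2-[(tert-butyldimethylsilyl)oxy]-3-(prop-1-en-2-yl)cyclopentyl]propan-1-ol | C=C(C)[C@H]1CC[C@H]([C@H](O[Si](C)(C)C(C)(C)C)CCO)[C@H]1O[Si](C)(C)C(C)(C)C | intermediate
24 | tert-butyl{(1R)-1-[(1R,2S,3R)-2-[(tert-butyldimethylsilyl)oxy]-3-(prop-1-en-2-yl)cyclopentyl]-3-iodopropoxy}dimethylsilane | C=C(C)[C@H]1CC[C@H]([C@H](O[Si](C)(C)C(C)(C)C)CCI)[C@H]1O[Si](C)(C)C(C)(C)C | intermediate
25 | ethyl 2-[bis(2-methylphenoxy)phosphoryl]acetate | CCOC(=O)CP(=O)(Oc1ccccc1C)Oc1ccccc1C | starting material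
26 | sodium salt (carbanion) of 25 (not isolated) | [Na+].CCOC(=O)[CH-]P(=O)(Oc1ccccc1C)Oc1ccccc1C | intermediate
27 | ethyl 2-[bis(2-methylphenoxy)phosphoryl]-5-[(tert-butyldimethylsilyl)oxy]-5-[(1R,2S,3R)-2-[(tert-butyldimethylsilyl)oxy]-3-(prop-1-en-2-yl)cyclopentyl]pentanoate (5R; mixture of C2 epimers) | C=C(C)[C@H]1CC[C@H]([C@H](O[Si](C)(C)C(C)(C)C)CCC(C(=O)OCC)P(=O)(Oc2ccccc2C)Oc2ccccc2C)[C@H]1O[Si](C)(C)C(C)(C)C | intermediate
28 | 1,1,4,4-tetramethoxybutane | COC(OC)CCC(OC)OC | starting material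
29 | butanedial (succinaldehyde) | O=CCCC=O | intermediate
30 | sodium salt (α-carbanion) of 27 (not isolated) | [Na+].C=C(C)[C@H]1CC[C@H]([C@H](O[Si](C)(C)C(C)(C)C)CC[C-](C(=O)OCC)P(=O)(Oc2ccccc2C)Oc2ccccc2C)[C@H]1O[Si](C)(C)C(C)(C)C | intermediate
31 | diethyl (2Z,6Z)-2,7-bis{(3R)-3-[(tert-butyldimethylsilyl)oxy]-3-[(1R,2S,3R)-2-[(tert-butyldimethylsilyl)oxy]-3-(prop-1-en-2-yl)cyclopentyl]propyl}octa-2,6-dienedioate | C=C(C)[C@H]1CC[C@H]([C@H](O[Si](C)(C)C(C)(C)C)CC/C(=C/CC/C=C(/CC[C@@H](O[Si](C)(C)C(C)(C)C)[C@H]2CC[C@H](C(=C)C)[C@@H]2O[Si](C)(C)C(C)(C)C)C(=O)OCC)C(=O)OCC)[C@H]1O[Si](C)(C)C(C)(C)C | intermediate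
32 | (2Z,6Z)-2,7-bis{(3R)-3-[(tert-butyldimethylsilyl)oxy]-3-[(1R,2S,3R)-2-[(tert-butyldimethylsilyl)oxy]-3-(prop-1-en-2-yl)cyclopentyl]propyl}octa-2,6-diene-1,8-diol | C=C(C)[C@H]1CC[C@H]([C@H](O[Si](C)(C)C(C)(C)C)CC/C(=C/CC/C=C(/CC[C@@H](O[Si](C)(C)C(C)(C)C)[C@H]2CC[C@H](C(=C)C)[C@@H]2O[Si](C)(C)C(C)(C)C)CO)CO)[C@H]1O[Si](C)(C)C(C)(C)C | intermediate
33 | bis(methanesulfonate) of 32 (not isolated) | C=C(C)[C@H]1CC[C@H]([C@H](O[Si](C)(C)C(C)(C)C)CC/C(=C/CC/C=C(/CC[C@@H](O[Si](C)(C)C(C)(C)C)[C@H]2CC[C@H](C(=C)C)[C@@H]2O[Si](C)(C)C(C)(C)C)COS(C)(=O)=O)COS(C)(=O)=O)[C@H]1O[Si](C)(C)C(C)(C)C | intermediate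
34 | (2Z,6Z)-1,8-dichloro-2,7-bis{(3R)-3-[(tert-butyldimethylsilyl)oxy]-3-[(1R,2S,3R)-2-[(tert-butyldimethylsilyl)oxy]-3-(prop-1-en-2-yl)cyclopentyl]propyl}octa-2,6-diene | C=C(C)[C@H]1CC[C@H]([C@H](O[Si](C)(C)C(C)(C)C)CC/C(=C/CC/C=C(/CC[C@@H](O[Si](C)(C)C(C)(C)C)[C@H]2CC[C@H](C(=C)C)[C@@H]2O[Si](C)(C)C(C)(C)C)CCl)CCl)[C@H]1O[Si](C)(C)C(C)(C)C | intermediate
35 | (2Z,6Z)-1,8-dichloro-2,7-bis{(3R)-3-hydroxy-3-[(1R,2S,3R)-2-hydroxy-3-(prop-1-en-2-yl)cyclopentyl]propyl}octa-2,6-diene | C=C(C)[C@H]1CC[C@H]([C@H](O)CC/C(=C/CC/C=C(/CC[C@@H](O)[C@H]2CC[C@H](C(=C)C)[C@@H]2O)CCl)CCl)[C@H]1O | intermediate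
36 | testudinariol A: (1S,2R,5S)-2-(prop-1-en-2-yl)-5-[(2R,5Z)-5-{4-[(3Z,6R)-6-[(1S,2S,3R)-2-hydroxy-3-(prop-1-en-2-yl)cyclopentyl]oxan-3-ylidene]butylidene}oxan-2-yl]cyclopentan-1-ol | C=C(C)[C@H]1CC[C@H]([C@H]2CC/C(=C/CC/C=C3/CC[C@H]([C@H]4CC[C@H](C(=C)C)[C@@H]4O)OC3)CO2)[C@H]1O | target

---

**Total step count:** 21
**Longest linear sequence:** 20 steps (steps 1–15 and 17–21; step 16 is a one-step side branch)

**Three steps most likely to fail**

Step 11 (carbonyl-ene cyclisation). The risks are a poor ratio against the all-cis isomer, chloride-trapped Prins products, or epimerisation of the aldehyde. The fallback sets out from 15 and comes back at 21, replacing the ene reaction by a nickel-catalysed alkylative allenyl-aldehyde cyclisation. Aldehyde 15 is homologated with dimethyl (1-diazo-2-oxopropyl)phosphonate and K2CO3 in MeOH to methyl (2R,3R)-2-(but-3-yn-1-yl)-3-[(tert-butyldimethylsilyl)oxy]-5-[(4-methoxybenzyl)oxy]pentanoate F1. Paraformaldehyde, CuBr and i-Pr2NH in refluxing dioxane extend F1 to the terminal allene methyl (2R,3R)-3-[(tert-butyldimethylsilyl)oxy]-5-[(4-methoxybenzyl)oxy]-2-(penta-3,4-dien-1-yl)pentanoate F2. Reduction with i-Bu2AlH gives (2S,3R)-3-[(tert-butyldimethylsilyl)oxy]-5-[(4-methoxybenzyl)oxy]-2-(penta-3,4-dien-1-yl)pentan-1-ol F3, and Dess–Martin oxidation gives (2R,3R)-3-[(tert-butyldimethylsilyl)oxy]-5-[(4-methoxybenzyl)oxy]-2-(penta-3,4-dien-1-yl)pentanal F4. Ni(cod)2 (10 mol %, zerovalent nickel) and Me2Zn in THF at 0 °C then join the aldehyde carbon to the proximal allene carbon through a nickelacycle while a methyl group from zinc is delivered to the central allene carbon. This gives 21 with the hydroxyl cis to the new isopropenyl group and trans to the side chain.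

Step 17 (double Z-selective olefination of butanedial). The risks are base-induced oligomerisation of the dialdehyde and incomplete Z,Z purity, since two alkenes are set at once. The fallback sets out from 27 and comes back at 31, building the two alkenes one at a time on a mono-protected linchpin. The sodium salt of 27 is condensed with commercial 4-[(tert-butyldimethylsilyl)oxy]butanal to give ethyl (2Z)-2-{(3R)-3-[(tert-butyldimethylsilyl)oxy]-3-[(1R,2S,3R)-2-[(tert-butyldimethylsilyl)oxy]-3-(prop-1-en-2-yl)cyclopentyl]propyl}-6-[(tert-butyldimethylsilyl)oxy]hex-2-enoate F5, from which any E isomer is removed by chromatography. The primary silyl ether alone is cleaved (HF·pyridine, pyridine, THF, 0 °C) to ethyl (2Z)-2-{(3R)-3-[(tert-butyldimethylsilyl)oxy]-3-[(1R,2S,3R)-2-[(tert-butyldimethylsilyl)oxy]-3-(prop-1-en-2-yl)cyclopentyl]propyl}-6-hydroxyhex-2-enoate F6. Dess–Martin oxidation gives ethyl (2Z)-2-{(3R)-3-[(tert-butyldimethylsilyl)oxy]-3-[(1R,2S,3R)-2-[(tert-butyldimethylsilyl)oxy]-3-(prop-1-en-2-yl)cyclopentyl]propyl}-6-oxohex-2-enoate F7, and a second olefination of F7 with the sodium salt of 27 delivers 31.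

Step 21 (double Williamson ring closure). The risks are SN2′ attack at the alkylidene carbon, intermolecular etherification, or loss of the allylic chloride during the preceding desilylation. The fallback sets out from 32 and comes back at 36, closing the rings by dehydration instead of halide displacement. Diol 32 is fully desilylated (HF·pyridine, pyridine, THF) to (2Z,6Z)-2,7-bis{(3R)-3-hydroxy-3-[(1R,2S,3R)-2-hydroxy-3-(prop-1-en-2-yl)cyclopentyl]propyl}octa-2,6-diene-1,8-diol F8. A Mitsunobu cyclodehydration (PPh3, diisopropyl azodicarboxylate, THF, high dilution, 0 °C → rt) activates only the primary allylic hydroxyls as alkoxyphosphonium ions. These are displaced by the neighbouring secondary hydroxyl, which acts as the nucleophile and so keeps its configuration, giving 36.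

**Further compounds**
F1 | step 11 | methyl (2R,3R)-2-(but-3-yn-1-yl)-3-[(tert-butyldimethylsilyl)oxy]-5-[(4-methoxybenzyl)oxy]pentanoate | COC(=O)[C@H](CCC#C)[C@H](O[Si](C)(C)C(C)(C)C)CCOCc1ccc(OC)cc1
F2 | step 11 | methyl (2R,3R)-3-[(tert-butyldimethylsilyl)oxy]-5-[(4-methoxybenzyl)oxy]-2-(penta-3,4-dien-1-yl)pentanoate | COC(=O)[C@H](CCC=C=C)[C@H](O[Si](C)(C)C(C)(C)C)CCOCc1ccc(OC)cc1
F3 | step 11 | (2S,3R)-3-[(tert-butyldimethylsilyl)oxy]-5-[(4-methoxybenzyl)oxy]-2-(penta-3,4-dien-1-yl)pentan-1-ol | OC[C@H](CCC=C=C)[C@H](O[Si](C)(C)C(C)(C)C)CCOCc1ccc(OC)cc1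
F4 | step 11 | (2R,3R)-3-[(tert-butyldimethylsilyl)oxy]-5-[(4-methoxybenzyl)oxy]-2-(penta-3,4-dien-1-yl)pentanal | O=C[C@H](CCC=C=C)[C@H](O[Si](C)(C)C(C)(C)C)CCOCc1ccc(OC)cc1
F5 | step 17 | ethyl (2Z)-2-{(3R)-3-[(tert-butyldimethylsilyl)oxy]-3-[(1R,2S,3R)-2-[(tert-butyldimethylsilyl)oxy]-3-(prop-1-en-2-yl)cyclopentyl]propyl}-6-[(tert-butyldimethylsilyl)oxy]hex-2-enoate | C=C(C)[C@H]1CC[C@H]([C@H](O[Si](C)(C)C(C)(C)C)CC/C(=C/CCCO[Si](C)(C)C(C)(C)C)C(=O)OCC)[C@H]1O[Si](C)(C)C(C)(C)C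
F6 | step 17 | ethyl (2Z)-2-{(3R)-3-[(tert-butyldimethylsilyl)oxy]-3-[(1R,2S,3R)-2-[(tert-butyldimethylsilyl)oxy]-3-(prop-1-en-2-yl)cyclopentyl]propyl}-6-hydroxyhex-2-enoate | C=C(C)[C@H]1CC[C@H]([C@H](O[Si](C)(C)C(C)(C)C)CC/C(=C/CCCO)C(=O)OCC)[C@H]1O[Si](C)(C)C(C)(C)C
F7 | step 17 | ethyl (2Z)-2-{(3R)-3-[(tert-butyldimethylsilyl)oxy]-3-[(1R,2S,3R)-2-[(tert-butyldimethylsilyl)oxy]-3-(prop-1-en-2-yl)cyclopentyl]propyl}-6-oxohex-2-enoate | C=C(C)[C@H]1CC[C@H]([C@H](O[Si](C)(C)C(C)(C)C)CC/C(=C/CCC=O)C(=O)OCC)[C@H]1O[Si](C)(C)C(C)(C)C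
F8 | step 21 | (2Z,6Z)-2,7-bis{(3R)-3-hydroxy-3-[(1R,2S,3R)-2-hydroxy-3-(prop-1-en-2-yl)cyclopentyl]propyl}octa-2,6-diene-1,8-diol | C=C(C)[C@H]1CC[C@H]([C@H](O)CC/C(=C/CC/C=C(/CC[C@@H](O)[C@H]2CC[C@H](C(=C)C)[C@@H]2O)CO)CO)[C@H]1O
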